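**Retrosynthetic overview**

1. Both depside esters are cut last: the ring B acyl–O4(ring A) bond (acid chloride of the ring C–ring B acid plus the ring A phenol) and the ring C acyl–O4(ring B) bond (2,4-bis(benzyloxy)-6-methylbenzoic acid plus 2,4-dihydroxy-6-methylbenzaldehyde, whose formyl carbon is the latent ring B carboxyl).
2. Ring A is the only ring that is built. Its C1 carries CO2Me between O2 on C2 and the methyl on C6, with the depside oxygen O4 on C4 para to C1. C1, C2, C3 and C6 are C5, C4, C3 and C6 of a 4-benzyloxy-6-methyl-2-pyrone-5-carboxylate; C4 (with O4) and C5 come from 1,1-bis(trimethylsilyloxy)ethene after loss of CO2 and silanol.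
3. The pyrone comes from dimethyl 3-oxopentanedioate by C-acetylation, lactonisation and O-benzylation.
4. Ring order: ring A is made by cycloaddition–cycloreversion; rings B and C are bought as arenes and joined in step 8; ring A is attached in step 11; one hydrogenolysis then frees the three phenols.

Key step: step 5

Remark: ring B is taken from purchased 2,4-dihydroxy-6-methylbenzaldehyde, so that its carboxyl travels as a formyl group until O2 is methylated; methyl orsellinate supplies ring C only. Pyrone numbering used below: O1, C2 (lactone C=O), C3 (H), C4 (OBn), C5 (CO2Me), C6 (Me).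

**Route**

Step 1
Reactants: 1 dimethyl 3-oxopentanedioate; 2 acetyl chloride
Product: 3 dimethyl 2-acetyl-3-oxopentanedioate
Conditions: MgCl2, pyridine, CH2Cl2, 0 °C to rt; aq. HCl work-up
Reagents that add atoms: none
Why: Magnesium-chelate (Rathke-type) C-acylation of the 1,3-dicarbonyl enolate at one of the two equivalent methylenes, the product chelate being too stabilised to take up a second acyl group.

Step 2
Reactants: 3 dimethyl 2-acetyl-3-oxopentanedioate
Product: 4 methyl 4-hydroxy-6-methyl-2-oxo-2H-pyran-5-carboxylate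
Conditions: conc. H2SO4, 0 °C to rt; then ice-water
Reagents that add atoms: none
Why: Acid-mediated enol lactonisation of a 3,5-dioxo ester to a 4-hydroxy-2-pyrone, in which the acetyl enol oxygen closes the only ring size within reach, a six-membered lactone, on the remote ester with loss of methanol.

Step 3
Reactants: 4 methyl 4-hydroxy-6-methyl-2-oxo-2H-pyran-5-carboxylate
Product: 5 methyl 4-(benzyloxy)-6-methyl-2-oxo-2H-pyran-5-carboxylate
Conditions: BnOH, PPh3, DIAD, THF, 0 °C to rt
Reagents that add atoms: benzyl alcohol, OCc1ccccc1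
Why: Mitsunobu O-alkylation of the acidic vinylogous acid, which should take place through O4 as is usual for 4-hydroxy-2-pyrones and avoids the C3-benzylation that benzyl halides and base can give.

Step 4
Reactants: 6 trimethylsilyl acetate
Product: 7 1,1-bis(trimethylsilyloxy)ethene
Conditions: LiN(iPr)2 (LDA), THF, −78 °C; Me3SiCl, −78 °C to rt; distillation under reduced pressure
Reagents that add atoms: chlorotrimethylsilane, C[Si](C)(C)Cl
Why: Kinetic enolisation of the silyl ester and O-silylation of the lithium enolate (ketene bis(silyl) acetal formation), the hard silicon electrophile being taken up on oxygen at low temperature.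

Step 5
Reactants: 5 methyl 4-(benzyloxy)-6-methyl-2-oxo-2H-pyran-5-carboxylate; 7 1,1-bis(trimethylsilyloxy)ethene
Product: 11 methyl 2-(benzyloxy)-4-hydroxy-6-methylbenzoate, via bridged lactone 8 (not isolated), via cyclohexadiene 9 (not isolated), via aryl silyl ether 10 (not isolated)
Conditions: 7 (3 equiv), PhMe, 130 °C, sealed tube; then 1 M HCl, THF, rt
Reagents that add atoms: none
Why: This is an inverse-electron-demand Diels–Alder reaction of an ester-bearing 2-pyrone with a ketene acetal followed by cycloreversion and eliminative aromatisation, a sequence known for alkoxycarbonyl-2-pyrones with ketene acetals. The nucleophilic CH2 of 7 bonds to pyrone C6, which is β to the C5 ester and the vinylogous terminus of the lactone carbonyl, and the acetal carbon bonds to C3, so ring A is closed by a polarised, asynchronous [4+2] addition across C3 and C6 to give bridged lactone 8. Retro-[4+2] loss of CO2 from 8 gives diene 9, and 1,2-loss of trimethylsilanol across the CH2–C(OSiMe3)2 bond aromatises it to 10; since the two silyloxy groups are identical, either may leave and one arene should result. The acidic work-up cleaves the aryl silyl ether, so O4 (from the acetal) emerges free while O2 (from the pyrone) keeps its benzyl group. No stereocentre survives, the two bridgeheads of 8 being lost on aromatisation. The selectivity needed is regiochemical (oxygen para, not meta, to the ester) and is secured by the match between the single nucleophilic terminus of 7 and the doubly activated C6 of 5, whereas C4, the other electrophilic site, is deactivated by its benzyloxy donor.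

Step 6
Reactants: 12 methyl orsellinate (methyl 2,4-dihydroxy-6-methylbenzoate)
Product: 13 methyl 2,4-bis(benzyloxy)-6-methylbenzoate
Conditions: BnBr (2.5 equiv), K2CO3, DMF, 70 °C
Reagents that add atoms: benzyl bromide, BrCc1ccccc1
Why: Williamson etherification, with heating in DMF to drive benzylation of the hydrogen-bonded 2-OH as well as the free 4-OH.

Step 7
Reactants: 13 methyl 2,4-bis(benzyloxy)-6-methylbenzoate
Product: 14 2,4-bis(benzyloxy)-6-methylbenzoic acid
Conditions: KOH, DMSO/H2O, 100 °C; then aq. HCl
Reagents that add atoms: potassium hydroxide, [K+].[OH-]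
Why: Saponification of a di-ortho-substituted benzoate, which needs poorly solvated hydroxide and heat but leaves aryl benzyl ethers untouched.

Step 8
Reactants: 14 2,4-bis(benzyloxy)-6-methylbenzoic acid; 15 2,4-dihydroxy-6-methylbenzaldehyde
Product: 16 4-formyl-3-hydroxy-5-methylphenyl 2,4-bis(benzyloxy)-6-methylbenzoate
Conditions: (CF3CO)2O, PhMe, rt; aq. NaHCO3 work-up
Reagents that add atoms: none
Why: Mixed-anhydride esterification with trifluoroacetic anhydride, the classical depside coupling, in which the acyl trifluoroacetate of the electron-rich hindered acid should acylate the free 4-OH while the 2-OH stays locked in its hydrogen bond to the formyl group.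

Step 9
Reactants: 16 4-formyl-3-hydroxy-5-methylphenyl 2,4-bis(benzyloxy)-6-methylbenzoate
Product: 17 4-formyl-3-methoxy-5-methylphenyl 2,4-bis(benzyloxy)-6-methylbenzoate
Conditions: MeI, K2CO3, DMF, rt to 40 °C
Reagents that add atoms: iodomethane, CI
Why: Williamson O-methylation of the chelated phenol, the diaryl ester being a di-ortho-substituted benzoate that carbonate and phenoxide should not cleave at this temperature.

Step 10
Reactants: 17 4-formyl-3-methoxy-5-methylphenyl 2,4-bis(benzyloxy)-6-methylbenzoate
Product: 18 4-{[2,4-bis(benzyloxy)-6-methylbenzoyl]oxy}-2-methoxy-6-methylbenzoic acid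
Conditions: NaClO2, NaH2PO4, 2-methyl-2-butene (excess), t-BuOH/THF/H2O, rt
Reagents that add atoms: sodium chlorite, [Na+].[O-]Cl=O
Why: Pinnick (Lindgren) oxidation of the aryl aldehyde to the acid, which spares esters and benzyl ethers, with 2-methyl-2-butene consuming the hypochlorous acid that would otherwise chlorinate the electron-rich ring C.

Step 11
Reactants: 18 4-{[2,4-bis(benzyloxy)-6-methylbenzoyl]oxy}-2-methoxy-6-methylbenzoic acid; 11 methyl 2-(benzyloxy)-4-hydroxy-6-methylbenzoate
Product: 20 methyl 2-(benzyloxy)-4-[(4-{[2,4-bis(benzyloxy)-6-methylbenzoyl]oxy}-2-methoxy-6-methylbenzoyl)oxy]-6-methylbenzoate, via acid chloride 19 (not isolated)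
Conditions: (COCl)2, cat. DMF, CH2Cl2, 0 °C to rt, evaporate; then 11, Et3N, DMAP, CH2Cl2, rt
Reagents that add atoms: none
Why: Acid chloride formation with oxalyl chloride under DMF catalysis followed by DMAP-catalysed esterification of O4, the only free phenol of 11, which the key step delivered unprotected.

Step 12
Reactants: 20 methyl 2-(benzyloxy)-4-[(4-{[2,4-bis(benzyloxy)-6-methylbenzoyl]oxy}-2-methoxy-6-methylbenzoyl)oxy]-6-methylbenzoate
Product: 21 target, methyl 4-[(4-{[2,4-dihydroxy-6-methylbenzoyl]oxy}-2-methoxy-6-methylbenzoyl)oxy]-2-hydroxy-6-methylbenzoate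
Conditions: H2 (1 atm), 10% Pd/C, EtOAc, rt
Reagents that add atoms: none
Why: Catalytic hydrogenolysis of the three aryl benzyl ethers over Pd/C, under which the two aryl esters, the methyl ester and the methyl ether should be inert.

**Compound list**

1 | dimethyl 3-oxopentanedioate | COC(=O)CC(=O)CC(=O)OC | starting material
2 | acetyl chloride | CC(Cl)=O | starting material
3 | dimethyl 2-acetyl-3-oxopentanedioate | COC(=O)CC(=O)C(C(C)=O)C(=O)OC | intermediate
4 | methyl 4-hydroxy-6-methyl-2-oxo-2H-pyran-5-carboxylate | COC(=O)C1=C(C)OC(=O)C=C1O | intermediate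
5 | methyl 4-(benzyloxy)-6-methyl-2-oxo-2H-pyran-5-carboxylate | COC(=O)C1=C(C)OC(=O)C=C1OCc1ccccc1 | intermediate
6 | trimethylsilyl acetate | CC(=O)O[Si](C)(C)C | starting material
7 | 1,1-bis(trimethylsilyloxy)ethene | C=C(O[Si](C)(C)C)O[Si](C)(C)C | intermediate
8 | methyl 5-(benzyloxy)-1-methyl-3-oxo-8,8-bis(trimethylsilyloxy)-2-oxabicyclo[2.2.2]oct-5-ene-6-carboxylate (racemic, one enantiomer drawn; the bridgehead pair is fixed by the bicycle) | C[C@@]12OC(=O)[C@@H](C(OCc3ccccc3)=C1C(=O)OC)C(O[Si](C)(C)C)(O[Si](C)(C)C)C2 | intermediate (not isolated)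
9 | methyl 6-(benzyloxy)-2-methyl-4,4-bis(trimethylsilyloxy)cyclohexa-1,5-diene-1-carboxylate | COC(=O)C1=C(C)CC(O[Si](C)(C)C)(O[Si](C)(C)C)C=C1OCc1ccccc1 | intermediate (not isolated)
10 | methyl 2-(benzyloxy)-6-methyl-4-(trimethylsilyloxy)benzoate | COC(=O)c1c(C)cc(O[Si](C)(C)C)cc1OCc1ccccc1 | intermediate (not isolated)
11 | methyl 2-(benzyloxy)-4-hydroxy-6-methylbenzoate | COC(=O)c1c(C)cc(O)cc1OCc1ccccc1 | intermediate
12 | methyl orsellinate (methyl 2,4-dihydroxy-6-methylbenzoate) | COC(=O)c1c(C)cc(O)cc1O | starting material
13 | methyl 2,4-bis(benzyloxy)-6-methylbenzoate | COC(=O)c1c(C)cc(OCc2ccccc2)cc1OCc1ccccc1 | intermediate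
14 | 2,4-bis(benzyloxy)-6-methylbenzoic acid | OC(=O)c1c(C)cc(OCc2ccccc2)cc1OCc1ccccc1 | intermediate
15 | 2,4-dihydroxy-6-methylbenzaldehyde | O=Cc1c(C)cc(O)cc1O | starting material
16 | 4-formyl-3-hydroxy-5-methylphenyl 2,4-bis(benzyloxy)-6-methylbenzoate | O=Cc1c(C)cc(OC(=O)c2c(C)cc(OCc3ccccc3)cc2OCc2ccccc2)cc1O | intermediate
17 | 4-formyl-3-methoxy-5-methylphenyl 2,4-bis(benzyloxy)-6-methylbenzoate | O=Cc1c(C)cc(OC(=O)c2c(C)cc(OCc3ccccc3)cc2OCc2ccccc2)cc1OC | intermediate
18 | 4-{[2,4-bis(benzyloxy)-6-methylbenzoyl]oxy}-2-methoxy-6-methylbenzoic acid | OC(=O)c1c(C)cc(OC(=O)c2c(C)cc(OCc3ccccc3)cc2OCc2ccccc2)cc1OC | intermediate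
19 | 4-{[2,4-bis(benzyloxy)-6-methylbenzoyl]oxy}-2-methoxy-6-methylbenzoyl chloride | ClC(=O)c1c(C)cc(OC(=O)c2c(C)cc(OCc3ccccc3)cc2OCc2ccccc2)cc1OC | intermediate (not isolated)
20 | methyl 2-(benzyloxy)-4-[(4-{[2,4-bis(benzyloxy)-6-methylbenzoyl]oxy}-2-methoxy-6-methylbenzoyl)oxy]-6-methylbenzoate | COC(=O)c1c(C)cc(OC(=O)c2c(C)cc(OC(=O)c3c(C)cc(OCc4ccccc4)cc3OCc3ccccc3)cc2OC)cc1OCc1ccccc1 | intermediate
21 | methyl 4-[(4-{[2,4-dihydroxy-6-methylbenzoyl]oxy}-2-methoxy-6-methylbenzoyl)oxy]-2-hydroxy-6-methylbenzoate (CNP0563156.0) | COC(=O)c1c(C)cc(OC(=O)c2c(C)cc(OC(=O)c3c(C)cc(O)cc3O)cc2OC)cc1O | target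

**Step count**

Total: 12 steps. Longest linear sequence: 7 steps (steps 6 to 12, from methyl orsellinate 12). The ring A arm counts 6 steps (1, 2, 3, 5, 11, 12), with step 4 as a one-step side arm.

**Steps most likely to fail**

1. Step 5. The benzyloxy donor on C4 and the methyl group on C6 make the pyrone a weaker and more hindered electron-poor diene than the parent ester pyrones. The cycloaddition may therefore be outrun by thermal O-to-C silyl migration in the ketene acetal, or a first Michael addition at C6 may be followed by ring opening instead of closure onto C3. The fallback sets out from methyl orsellinate 12 and comes back at 11 by protecting-group differentiation of a bought arene. Allylation of the non-chelated 4-OH (allyl bromide, 1.05 equiv, K2CO3, acetone, reflux) should give methyl 4-(allyloxy)-2-hydroxy-6-methylbenzoate F1. Benzylation of the chelated 2-OH (BnBr, K2CO3, DMF, 70 °C) should give methyl 4-(allyloxy)-2-(benzyloxy)-6-methylbenzoate F2. Allyl transfer to morpholine with Pd(PPh3)4 in THF at rt should then deliver 11.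

2. Step 3. The pyrone oxyanion is ambident, and alkylation may go to C3 or to the lactone oxygen (giving a 2-benzyloxy-4-pyrone) instead of O4. The fallback sets out from 4 and comes back at 5; it forms the C4–O bond by substitution at the pyrone carbon, so the ambident anion is never alkylated. POCl3 with Et3N at 70 °C should convert 4 into methyl 4-chloro-6-methyl-2-oxo-2H-pyran-5-carboxylate F3, a vinylogous acid chloride. Addition–elimination of sodium benzyloxide (BnOH, NaH, THF, −20 °C) at C4 should then give 5.

3. Step 10. Hypochlorous acid may chlorinate the bis(benzyloxy) ring C faster than the scavenger removes it, or the di-ortho-substituted aldehyde may oxidise sluggishly. The fallback sets out from 14 and comes back at 18; it carries the ring B carboxyl as an allyl ester, so no oxidation is needed. Purchased 2,4-dihydroxy-6-methylbenzoic acid (orsellinic acid) F4 is alkylated on the carboxylate (allyl bromide, KHCO3, DMF, rt) to give allyl 2,4-dihydroxy-6-methylbenzoate F5. Coupling of F5 with 14 under the conditions of step 8 ((CF3CO)2O, PhMe, rt) should give allyl 4-{[2,4-bis(benzyloxy)-6-methylbenzoyl]oxy}-2-hydroxy-6-methylbenzoate F6. Methylation (MeI, K2CO3, DMF) should give allyl 4-{[2,4-bis(benzyloxy)-6-methylbenzoyl]oxy}-2-methoxy-6-methylbenzoate F7. Deallylation with Pd(PPh3)4 and morpholine in THF, then acidification, should give 18.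

**Further compounds**

F1 | step 5 | methyl 4-(allyloxy)-2-hydroxy-6-methylbenzoate | COC(=O)c1c(C)cc(OCC=C)cc1O
F2 | step 5 | methyl 4-(allyloxy)-2-(benzyloxy)-6-methylbenzoate | COC(=O)c1c(C)cc(OCC=C)cc1OCc1ccccc1
F3 | step 3 | methyl 4-chloro-6-methyl-2-oxo-2H-pyran-5-carboxylate | COC(=O)C1=C(C)OC(=O)C=C1Cl
F4 | step 10 | 2,4-dihydroxy-6-methylbenzoic acid (orsellinic acid, purchased) | OC(=O)c1c(C)cc(O)cc1O
F5 | step 10 | allyl 2,4-dihydroxy-6-methylbenzoate | C=CCOC(=O)c1c(C)cc(O)cc1O
F6 | step 10 | allyl 4-{[2,4-bis(benzyloxy)-6-methylbenzoyl]oxy}-2-hydroxy-6-methylbenzoate | C=CCOC(=O)c1c(C)cc(OC(=O)c2c(C)cc(OCc3ccccc3)cc2OCc2ccccc2)cc1O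
F7 | step 10 | allyl 4-{[2,4-bis(benzyloxy)-6-methylbenzoyl]oxy}-2-methoxy-6-methylbenzoate | C=CCOC(=O)c1c(C)cc(OC(=O)c2c(C)cc(OCc3ccccc3)cc2OCc2ccccc2)cc1OC
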